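## Retrosynthetic overview

1. The target is 3-O-galloyl-epicatechin-(4β→8)-3-O-galloyl-epicatechin-(4β→6)-catechin. The last operations are global hydrogenolysis (19 benzyl ethers, two C8 bromine caps) after a double, inverting galloylation of a bis(3β-carbinol).
2. The carbinols come from a trimeric diketone. Both interflavan C–C bonds are cut as enolonium couplings: C4 of a flavan-3-one (an enolate carbon made electrophilic by two-electron oxidation) joins a nucleophilic ring-A carbon.
3. Order of bond formation: the 4β→8 bond first (C8-capped ketone + tetra-O-benzylcatechin), then 3-OH to ketone in the new middle unit, then the 4β→6 bond (keto-dimer + C8-capped catechin).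
4. No ring is built. All three flavan skeletons (rings A, B and the pyran ring) come intact from (+)-catechin; the gallates come from 3,4,5-tris(benzyloxy)benzoic acid.

Assumption: the identifier is taken to mean exactly the given SMILES, read as upper and middle units 2R,3R with 3-O-gallate and 4β linkages, terminal unit (2R,3S)-catechin linked through C6.

## Route

Step 1
Reactants: 1 (+)-catechin
Product: 2 5,7,3',4'-tetra-O-benzyl-(+)-catechin
Conditions: BnBr (4.4 equiv), K2CO3, DMF, 0 °C to rt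
Reagents that add atoms: benzyl bromide, BrCc1ccccc1
Why: Williamson etherification under weak base alkylates only the four phenols, leaving the secondary 3-OH free and C2 (R) and C3 (S) untouched.

Step 2
Reactants: 2 5,7,3',4'-tetra-O-benzyl-(+)-catechin
Product: 3 8-bromo-5,7,3',4'-tetra-O-benzyl-(+)-catechin
Conditions: NBS (1.0 equiv), CH2Cl2, −78 °C to rt
Reagents that add atoms: N-bromosuccinimide, O=C1CCC(=O)N1Br
Why: Electrophilic aromatic bromination of the benzylated phloroglucinol ring A goes to C8 (one benzyloxy neighbour plus the ring oxygen) rather than the more hindered C6, installing the cap that later blocks C8.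

Step 3
Reactants: 3 8-bromo-5,7,3',4'-tetra-O-benzyl-(+)-catechin
Product: 4 (2R)-8-bromo-5,7-bis(benzyloxy)-2-[3,4-bis(benzyloxy)phenyl]chroman-3-one
Conditions: Dess–Martin periodinane (1.5 equiv), wet CH2Cl2, rt
Reagents that add atoms: none
Why: Dess–Martin oxidation converts the secondary alcohol into the flavan-3-one under non-basic conditions, so the enolisable C2 stereocentre (R) is kept.

Step 4
Reactants: 3 8-bromo-5,7,3',4'-tetra-O-benzyl-(+)-catechin
Product: 5 8-bromo-3,5,7,3',4'-penta-O-benzyl-(+)-catechin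
Conditions: NaH, BnBr, DMF, 0 °C to rt
Reagents that add atoms: benzyl bromide, BrCc1ccccc1
Why: Williamson etherification of the 3-alkoxide masks the terminal-unit 3-OH so it cannot compete in the later esterification; no stereocentre is involved.

Step 5
Reactants: 4 (2R)-8-bromo-tetra-O-benzyl-flavan-3-one; 2 5,7,3',4'-tetra-O-benzyl-(+)-catechin (3 equiv, excess recovered)
Product: 7 keto-alcohol dimer 8-bromo-tetra-O-benzyl-3-oxoflavan-(4β→8)-tetra-O-benzylcatechin, via enolonium tetrafluoroborate 6 (not isolated)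
Conditions: AgBF4 (2.5 equiv), 2,6-di-tert-butyl-4-methylpyridine (2.5 equiv), THF, 60 °C, dark
Reagents that add atoms: none
Why: Silver-mediated oxidative coupling of a flavan-3-one (enolonium chemistry): monovalent silver oxidises the C4 enol of 4 by two electrons to the α-keto benzylic cation 6, which cannot self-condense at its capped C8 and is captured in a Friedel–Crafts step by C8 of 2; axial attack trans to the C2 aryl group sets the new C4 as 4β.

Step 6
Reactants: 7 keto-alcohol dimer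
Product: 8 diketone dimer 8-bromo-tetra-O-benzyl-3-oxoflavan-(4β→8)-tetra-O-benzyl-3-oxoflavan
Conditions: Dess–Martin periodinane (1.5 equiv), wet CH2Cl2, rt
Reagents that add atoms: none
Why: Dess–Martin oxidation of the only free hydroxyl turns the second unit into a flavan-3-one with an enolisable C4 methylene, under neutral conditions that do not epimerise the α-keto C2 and C4 centres.

Step 7
Reactants: 8 diketone dimer; 5 8-bromo-3,5,7,3',4'-penta-O-benzyl-(+)-catechin (3 equiv, excess recovered)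
Product: 10 trimer diketone 8-bromo-3-oxoflavan-(4β→8)-3-oxoflavan-(4β→6)-8-bromo-penta-O-benzylcatechin, via enolonium tetrafluoroborate 9 (not isolated)
Conditions: AgBF4 (2.2 equiv), 2,6-di-tert-butyl-4-methylpyridine (2.2 equiv), THF, 60 °C, dark
Reagents that add atoms: none
Why: Proposed new method: site-selective enolonium formation in a diketone. The C4 methylene of the middle unit enolises and is oxidised by monovalent silver far faster than the hindered tertiary C4–H of the upper unit, and cation 9 is trapped at C6 of 5 (its only free ring-A carbon) by axial attack trans to the C2 aryl group, giving 4β. The closest known reaction type is the silver-mediated oxidative coupling of monomeric 3-oxoflavans with flavan-3-ol nucleophiles, combined with C8 halogen capping to direct 4→6 bond formation.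

Step 8
Reactants: 10 trimer diketone
Product: 11 trimer diol with both upper units 2,3-trans-3,4-cis (3β-OH)
Conditions: NaBH4, CeCl3·7H2O, THF/MeOH (4:1), −40 °C
Reagents that add atoms: none
Why: Luche reduction: in each 2,4-trans 4-aryl-flavan-3-one the 4-aryl group is pseudoaxial (peri strain with 5-OBn) and shields the β face, so hydride adds axially from the α face to give the equatorial 3β-carbinol, and the cerium medium suppresses enolisation so C2 and C4 keep their configuration.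

Step 9
Reactants: 11 trimer diol; 12 3,4,5-tris(benzyloxy)benzoic acid (6 equiv)
Product: 13 nonadeca-O-benzyl-8,8''-dibromo derivative of the target
Conditions: PPh3 (6 equiv), DIAD (6 equiv), toluene/THF, 0 to 50 °C
Reagents that add atoms: none
Why: Double Mitsunobu esterification: SN2 displacement of each oxyphosphonium by the carboxylate of 12 inverts C3, turning the equatorial 3β-carbinols into axial 3α-gallates (2,3-cis-3,4-trans, the epicatechin gallate pattern); the benzylated terminal 3-oxygen cannot react.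

Step 10
Reactants: 13 protected trimer
Product: 14 CNP0154615.1
Conditions: H2 (1 atm), Pd(OH)2/C, Et3N (2.2 equiv), THF/MeOH/H2O, rt
Reagents that add atoms: none
Why: Catalytic hydrogenolysis cleaves all 19 benzyl ethers and, with Et3N as HBr scavenger, both C8–Br caps, without touching the gallate esters, the interflavan bonds or any stereocentre.

## Compound list

1 | (+)-catechin, (2R,3S)-2-(3,4-dihydroxyphenyl)chromane-3,5,7-triol | O[C@H]1Cc2c(O)cc(O)cc2O[C@@H]1c1ccc(O)c(O)c1 | starting material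

2 | 5,7,3',4'-tetra-O-benzyl-(+)-catechin (2R,3S, free 3-OH) | O[C@H]1Cc2c(OCc3ccccc3)cc(OCc3ccccc3)cc2O[C@@H]1c1ccc(OCc2ccccc2)c(OCc2ccccc2)c1 | intermediate

3 | 8-bromo-5,7,3',4'-tetra-O-benzyl-(+)-catechin (2R,3S) | O[C@H]1Cc2c(OCc3ccccc3)cc(OCc3ccccc3)c(Br)c2O[C@@H]1c1ccc(OCc2ccccc2)c(OCc2ccccc2)c1 | intermediate

4 | (2R)-8-bromo-5,7-bis(benzyloxy)-2-[3,4-bis(benzyloxy)phenyl]chroman-3-one | O=C1Cc2c(OCc3ccccc3)cc(OCc3ccccc3)c(Br)c2O[C@@H]1c1ccc(OCc2ccccc2)c(OCc2ccccc2)c1 | intermediate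

5 | 8-bromo-3,5,7,3',4'-penta-O-benzyl-(+)-catechin (2R,3S) | c1ccccc1CO[C@H]2Cc3c(OCc4ccccc4)cc(OCc4ccccc4)c(Br)c3O[C@@H]2c2ccc(OCc3ccccc3)c(OCc3ccccc3)c2 | intermediate

6 | C4 enolonium of 4: (2R)-8-bromo-5,7-bis(benzyloxy)-2-[3,4-bis(benzyloxy)phenyl]-3-oxochroman-4-ylium tetrafluoroborate | O=C1[CH+]c2c(OCc3ccccc3)cc(OCc3ccccc3)c(Br)c2O[C@@H]1c1ccc(OCc2ccccc2)c(OCc2ccccc2)c1.F[B-](F)(F)F | intermediate

7 | keto-alcohol dimer: upper unit (2R)-8-bromo-5,7,3',4'-tetra-O-benzyl-3-oxoflavan (2-aryl α, 4-aryl β, 2,4-trans) bonded C4→C8 to 5,7,3',4'-tetra-O-benzyl-(+)-catechin (2R,3S, free 3-OH) | O=C1[C@@H](c2c(OCc4ccccc4)cc(OCc4ccccc4)c3c2O[C@H](c4ccc(OCc5ccccc5)c(OCc5ccccc5)c4)[C@@H](O)C3)c2c(OCc3ccccc3)cc(OCc3ccccc3)c(Br)c2O[C@@H]1c1ccc(OCc2ccccc2)c(OCc2ccccc2)c1 | intermediate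

8 | diketone dimer: as 7 but with the second unit oxidised to the (2R)-3-oxoflavan (C4 methylene) | O=C1[C@@H](c2c(OCc4ccccc4)cc(OCc4ccccc4)c3c2O[C@H](c4ccc(OCc5ccccc5)c(OCc5ccccc5)c4)C(=O)C3)c2c(OCc3ccccc3)cc(OCc3ccccc3)c(Br)c2O[C@@H]1c1ccc(OCc2ccccc2)c(OCc2ccccc2)c1 | intermediate

9 | C4 enolonium of 8 (cation at C4 of the C8-linked 3-oxoflavan unit), tetrafluoroborate | O=C1[C@@H](c2c(OCc4ccccc4)cc(OCc4ccccc4)c3c2O[C@H](c4ccc(OCc5ccccc5)c(OCc5ccccc5)c4)C(=O)[CH+]3)c2c(OCc3ccccc3)cc(OCc3ccccc3)c(Br)c2O[C@@H]1c1ccc(OCc2ccccc2)c(OCc2ccccc2)c1.F[B-](F)(F)F | intermediate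

10 | trimer diketone: (2R)-8-bromo-tetra-O-benzyl-3-oxoflavan-(4β→8)-(2R)-tetra-O-benzyl-3-oxoflavan-(4β→6)-8-bromo-penta-O-benzyl-(+)-catechin; both keto units 2,4-trans | O=C1[C@@H](c2c(OCc4ccccc4)cc(OCc4ccccc4)c3c2O[C@H](c4ccc(OCc5ccccc5)c(OCc5ccccc5)c4)C(=O)[C@H]3c2c(OCc4ccccc4)c(Br)c3c(c2OCc4ccccc4)C[C@H](OCc4ccccc4)[C@@H](c4ccc(OCc5ccccc5)c(OCc5ccccc5)c4)O3)c2c(OCc3ccccc3)cc(OCc3ccccc3)c(Br)c2O[C@@H]1c1ccc(OCc2ccccc2)c(OCc2ccccc2)c1 | intermediate

11 | trimer diol: as 10 with both ketones reduced to 3β-OH (upper and middle units 2-aryl α, 3-OH β, 4-aryl β, i.e. 2,3-trans-3,4-cis) | O[C@H]1[C@@H](c2c(OCc4ccccc4)cc(OCc4ccccc4)c3c2O[C@H](c4ccc(OCc5ccccc5)c(OCc5ccccc5)c4)[C@@H](O)[C@H]3c2c(OCc4ccccc4)c(Br)c3c(c2OCc4ccccc4)C[C@H](OCc4ccccc4)[C@@H](c4ccc(OCc5ccccc5)c(OCc5ccccc5)c4)O3)c2c(OCc3ccccc3)cc(OCc3ccccc3)c(Br)c2O[C@@H]1c1ccc(OCc2ccccc2)c(OCc2ccccc2)c1 | intermediate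

12 | 3,4,5-tris(benzyloxy)benzoic acid | OC(=O)c1cc(OCc2ccccc2)c(OCc2ccccc2)c(OCc2ccccc2)c1 | starting material

13 | protected target: 3-O-(tri-O-benzylgalloyl)-8-bromo-tetra-O-benzyl-epicatechin-(4β→8)-3-O-(tri-O-benzylgalloyl)-tetra-O-benzyl-epicatechin-(4β→6)-8-bromo-penta-O-benzyl-catechin (upper units 2,3-cis-3,4-trans) | O=C(O[C@@H]1[C@@H](c2c(OCc4ccccc4)cc(OCc4ccccc4)c3c2O[C@H](c4ccc(OCc5ccccc5)c(OCc5ccccc5)c4)[C@H](OC(=O)c4cc(OCc5ccccc5)c(OCc5ccccc5)c(OCc5ccccc5)c4)[C@H]3c2c(OCc4ccccc4)c(Br)c3c(c2OCc4ccccc4)C[C@H](OCc4ccccc4)[C@@H](c4ccc(OCc5ccccc5)c(OCc5ccccc5)c4)O3)c2c(OCc3ccccc3)cc(OCc3ccccc3)c(Br)c2O[C@@H]1c1ccc(OCc2ccccc2)c(OCc2ccccc2)c1)c1cc(OCc2ccccc2)c(OCc2ccccc2)c(OCc2ccccc2)c1 | intermediate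

14 | CNP0154615.1, 3-O-galloyl-(−)-epicatechin-(4β→8)-3-O-galloyl-(−)-epicatechin-(4β→6)-(+)-catechin | O=C(O[C@@H]1[C@@H](c2c(O)cc(O)c3c2O[C@H](c2ccc(O)c(O)c2)[C@H](OC(=O)c2cc(O)c(O)c(O)c2)[C@H]3c2c(O)cc3c(c2O)C[C@H](O)[C@@H](c2ccc(O)c(O)c2)O3)c2c(O)cc(O)cc2O[C@@H]1c1ccc(O)c(O)c1)c1cc(O)c(O)c(O)c1 | target

## Step count and risks

Total step count: 10. Longest linear sequence: 9 steps (1 → 2 → 3 → 4 → 7 → 8 → 10 → 11 → 13 → 14).

Most likely to fail, first: step 7. The diketone 8 must be oxidised only at the middle-unit methylene, the nucleophilic C6 of 5 is hindered and slightly deactivated by bromine, and the upper-unit C4 (α to a ketone) could epimerise under the silver salt. The fallback reverses the order of bond formation so that the hindered C6 nucleophile meets a simple monomeric enolonium. It sets out from 2: Dess–Martin oxidation gives the uncapped ketone (2R)-5,7-bis(benzyloxy)-2-[3,4-bis(benzyloxy)phenyl]chroman-3-one F1. F1 is added slowly to AgBF4, the hindered pyridine and 5 (4 equiv) to give the 4β→6 keto-dimer tetra-O-benzyl-3-oxoflavan-(4β→6)-8-bromo-penta-O-benzylcatechin F2. F2, which has a free C8 on its keto unit, then replaces 2 as the nucleophile toward enolonium 6 generated from 4 as in step 5. This gives the trimer diketone directly, and the fallback comes back to the route at 10.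

Second: step 9. Two hindered secondary carbinols must be inverted by a carboxylate of only moderate acidity; the oxyphosphonium may fail to form, and participation by the ring oxygen or elimination can compete. The fallback separates activation from substitution. It sets out from 11: Tf2O and pyridine in CH2Cl2 at −40 °C give the bis(trifluoromethanesulfonate) of the trimer diol F3. F3 is displaced with inversion by the caesium carboxylate formed in the flask from 12 and Cs2CO3 (18-crown-6, toluene, rt), and the fallback comes back to the route at 13.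

Third: step 5. The silver oxidation has to outrun O-alkylation by the free 3-OH of 2 and acid- or silver-promoted epimerisation of the new C4. The fallback forms the enolonium as a discrete species at low temperature instead of by silver oxidation. It sets out from 4: TMSOTf and Et3N in CH2Cl2 give the trimethylsilyl enol ether (2R)-8-bromo-5,7-bis(benzyloxy)-2-[3,4-bis(benzyloxy)phenyl]-3-(trimethylsilyloxy)-2H-chromene F4. F4 is treated with PhI(OH)OTs and BF3·OEt2 at −78 °C (trivalent-iodine enolonium chemistry, delivering the same cation as 6) and then with 2, and the fallback comes back to the route at 7.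

Further compounds

F1 | step 7 | (2R)-5,7-bis(benzyloxy)-2-[3,4-bis(benzyloxy)phenyl]chroman-3-one | O=C1Cc2c(OCc3ccccc3)cc(OCc3ccccc3)cc2O[C@@H]1c1ccc(OCc2ccccc2)c(OCc2ccccc2)c1

F2 | step 7 | (2R)-5,7,3',4'-tetra-O-benzyl-3-oxoflavan-(4β→6)-8-bromo-3,5,7,3',4'-penta-O-benzyl-(+)-catechin (keto unit 2,4-trans) | c1c(OCc4ccccc4)cc(OCc4ccccc4)c3c1O[C@H](c4ccc(OCc5ccccc5)c(OCc5ccccc5)c4)C(=O)[C@H]3c2c(OCc4ccccc4)c(Br)c3c(c2OCc4ccccc4)C[C@H](OCc4ccccc4)[C@@H](c4ccc(OCc5ccccc5)c(OCc5ccccc5)c4)O3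

F3 | step 9 | bis(trifluoromethanesulfonate) of trimer diol 11 (both 3β-O-triflates) | FC(F)(F)S(=O)(=O)O[C@H]1[C@@H](c2c(OCc4ccccc4)cc(OCc4ccccc4)c3c2O[C@H](c4ccc(OCc5ccccc5)c(OCc5ccccc5)c4)[C@@H](OS(=O)(=O)C(F)(F)F)[C@H]3c2c(OCc4ccccc4)c(Br)c3c(c2OCc4ccccc4)C[C@H](OCc4ccccc4)[C@@H](c4ccc(OCc5ccccc5)c(OCc5ccccc5)c4)O3)c2c(OCc3ccccc3)cc(OCc3ccccc3)c(Br)c2O[C@@H]1c1ccc(OCc2ccccc2)c(OCc2ccccc2)c1

F4 | step 5 | (2R)-8-bromo-5,7-bis(benzyloxy)-2-[3,4-bis(benzyloxy)phenyl]-3-(trimethylsilyloxy)-2H-chromene | C[Si](C)(C)OC1=Cc2c(OCc3ccccc3)cc(OCc3ccccc3)c(Br)c2O[C@@H]1c1ccc(OCc2ccccc2)c(OCc2ccccc2)c1
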